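## The problem

The target (23) is a stilbenolignan. An (E)-3,5-dihydroxystilbene (ring C is the resorcinol ring) has its other aryl ring, ring B, fused through two oxygens to a 1,4-dioxane. C7 of the dioxane carries ring A (4-hydroxy-3,5-dimethoxyphenyl) and C8 carries the hydroxymethyl carbon C9. The two substituents are trans and the structure is the (7R,8R) isomer, (2R,3R) in benzodioxine numbering.

A synthesis has to solve three things:

- **Regiochemistry.** The ring B oxygen para to the stilbene carbon must be bonded to C8 and the oxygen meta to it to C7, so the two oxygens of a 4-substituted catechol must be told apart.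
- **Stereochemistry.** C8 is an ordinary secondary ether carbon that does not ionise. C7 is a benzylic ether carbon para to a phenol and can ionise. C8 can therefore control C7, but not the reverse.
- **Sensitivity.** The target has three free phenols, a primary alcohol and an oxidisable stilbene. Its C7–O bond becomes labile to acid and base once the ring A phenol is free. Hydrogenolysis, strong acid and long exposure to base are excluded late in the route.

The enabling feature is that C7 is benzylic and para to the ring A hydroxyl, which is flanked by two methoxy groups. Its bond to the ring B oxygen can be formed and re-formed through a para-quinone methide. Only C8 then has to be introduced as a single enantiomer; C7 can be left to thermodynamic control.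

## Retrosynthesis

**Stilbene last.** The bond between ring B and the vinyl carbon of 23 is cut, after the two ring C phenols are masked as acetates (22). This gives bromobenzodioxane 18 and 3,5-diacetoxystyrene 21, joined forward by a Heck reaction. Cutting through the C=C bond instead (Wittig or Horner–Wadsworth–Emmons) would need a formyl group on ring B, but here the formyl group of the ring B starting material is spent as a latent phenol. Bromine is inert in every earlier step and is the natural handle. The cut keeps the oxidation-prone resorcinol stilbene out of all but the last two steps. The forward coupling must tolerate the free phenol and alcohol of 18 and give the E alkene. Styrene 21 comes from aldehyde 19 through 20.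

**Dioxane ring through the O–C7 bond (key step).** In 18 the bond between C7 and the ring B oxygen meta to bromine is cut. This gives the open tetraol 16, in which C8 is already bonded to the oxygen para to bromine. The forward reaction runs through quinone methide 17. Cutting O–C8 instead would be a stereospecific displacement that needs both stereocentres in place beforehand. Cutting both C–O bonds (oxidative coupling of a catechol with a sinapyl unit) controls neither regiochemistry nor absolute configuration. With the O–C7 cut, either C7 epimer of 16 serves, so the precursor has one stereocentre of consequence instead of two. The forward step must give the trans isomer, leave C8 untouched, and close onto the ring B oxygen faster than 17 is captured intermolecularly.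

**Oxidation level and protection.** Tetraol 16 is traced to tris-silyl ether 15 and then to aryl ketone 14. No skeletal bond is cut. The reduction of 14 need not be diastereoselective. The three silyl groups (ring A phenol, ring B phenol, C9 hydroxyl) are the same, so one fluoride treatment frees everything the key step needs.

**C7–ring A bond.** Ketone 14 is cut between C7 and ring A into Weinreb amide 10 and arylmagnesium bromide 13. Reagent 13 comes from silyl ether 12 of the commercial bromophenol 11. Adding 13 to an α-aryloxy aldehyde would be one step shorter, but such an aldehyde is configurationally fragile at C8. The chelated Weinreb adduct keeps C8 safe until the quench. The cut splits the molecule into ring A and a three-carbon ring B ether.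

**Second ring B oxygen from a formyl group.** Amide 10 goes back through phenol 9 and aryl formate 8 to aldehyde 7. The oxygen meta to bromine arises by Baeyer–Villiger oxidation of the formyl group. This is what differentiates the two ring B oxygens: in 7 one is already the C8 ether and the other is still carbon. A 4-bromocatechol would need a regioselective mono-alkylation that cannot be relied on.

**C8–O bond and the source of chirality.** In 7 the bond from C8 to the oxygen para to bromine is cut, giving 5-bromosalicylaldehyde 6 and triflate 5. The forward SN2 displacement inverts and sets (R)-C8. Triflate 5 comes from L-serine 1 through (S)-glyceric acid 2, methyl ester 3 and primary silyl ether 4. The chiral pool is preferred over asymmetric dihydroxylation of a cinnamate because only one stereocentre is wanted, and it is wanted at a carbon that never ionises.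

## Roads not taken

**Alternative 1: building ring C by polyketide aldol aromatisation.**
- *Cut:* one C–C bond of the resorcinol ring, and with it the whole ring, which is assembled from a dioxinone chain.
- *Forward key step:* mild base folds the diketo-dioxinone A2 by aldol condensation between the dioxinone α-carbon and the styryl ketone carbon; dehydration gives the resorcylate stilbene A1.
- *Merits:* no transition metal, mild conditions, and the E alkene is carried in from a cinnamoyl unit.
- *Weak points:* ring C of the target is a plain symmetrical 3,5-dihydroxyphenyl group that is commercial as 19. A1 carries an extra carboxyl carbon that the target lacks, so unmasking and decarboxylation on a polyphenolic stilbene would follow. The benzodioxane with both stereocentres must already be present in A2, so the real difficulty of the target is left unaddressed.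
- *Comparison:* this road is better in avoiding a late palladium coupling on a substrate with free hydroxyls. The chosen plan sets against that a two-step endgame from a commercial aldehyde and no superfluous carbon to remove.

**Alternative 2: oxocarbenium Sakurai annulation.**
- *Cut:* both the O–C7 and the C7–C8 bond in one operation.
- *Forward key step:* the phenol of allylsilane A5 exchanges into the dimethyl acetal A4. The mixed acetal ionises, and the γ-carbon of the allylsilane attacks C7 to give the vinyl benzodioxane A3.
- *Merits:* the most convergent of the roads; two bonds, the ring and both stereocentres form in one step from achiral pieces.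
- *Weak points:* A4 and A5 are achiral, so A3 would be racemic unless a chiral acid controls the oxocarbenium ion pair, which is not an established solution for this ring system. The mixed acetal can also ionise by losing the aryloxide, which is the better leaving group. The vinyl group must be degraded to C9 through an epimerisable α-aryloxy aldehyde. The ester must be converted to the stilbene over several steps. The benzyl ether would finally have to be removed beside a stilbene alkene.
- *Comparison:* this road forms more bonds in its key step and would be shorter to the ring. The chosen plan sets against that a secure absolute configuration from the chiral pool and no adjustment at C9 or the ring B handle.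

**Alternative 3: phenoxide 6-exo opening of a terminal epoxide.**
- *Cut:* the O–C8 bond.
- *Forward key step:* the phenoxide of epoxy phenol A7, which has the (7R,8S) configuration, attacks C8 with inversion. This closes the dioxane and releases the C9 hydroxyl, giving aldehyde A6.
- *Merits:* the closure is stereospecific and runs under base, with no cationic intermediate and no risk to C8. The formyl group of A6 allows a metal-free olefination endgame.
- *Weak points:* both stereocentres must be set before the ring closes. The C7 aryl ether must be made stereospecifically at an ionisable, electron-rich benzylic carbon, and the oxygen concerned is meta to the formyl group, so nucleophilic aromatic substitution is not available. Attack at the hindered internal epoxide carbon (6-exo) must beat attack at the terminal carbon (7-endo). An error at C7 is not corrected later.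
- *Comparison:* this road is better where kinetic definition matters, for instance if equilibration in the chosen plan were slow or C8 eroded. The chosen plan sets against that a single stereocentre to install and a C7 that corrects itself.

Key step: step 13

Remark on the chemistry: 15 and 16 are carried as mixtures of the two C7 epimers (their SMILES leave C7 open), which is harmless because both epimers ionise to the same quinone methide 17.

## Route

Step 1
Reactants: 1 L-serine
Product: 2 (S)-glyceric acid, (2S)-2,3-dihydroxypropanoic acid
Conditions: NaNO2, H2SO4 (aq), 0 °C → rt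
Reagents that add atoms: water, O
Why: Diazotisation of an α-amino acid; the carboxylate displaces dinitrogen to an α-lactone and water reopens it, so two inversions return the (S) configuration.

Step 2
Reactants: 2 (S)-glyceric acid
Product: 3 methyl (2S)-2,3-dihydroxypropanoate
Conditions: MeOH, H2SO4 (cat.), reflux
Reagents that add atoms: methanol, CO
Why: Fischer esterification of the crude acid; the stereocentre is not involved.

Step 3
Reactants: 3 methyl (2S)-2,3-dihydroxypropanoate
Product: 4 methyl (2S)-3-[(tert-butyldimethylsilyl)oxy]-2-hydroxypropanoate
Conditions: TBSCl, imidazole, CH2Cl2, 0 °C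
Reagents that add atoms: tert-butyldimethylsilyl chloride, CC(C)(C)[Si](C)(C)Cl
Why: Selective silylation of the primary hydroxyl of a 1,2-diol with a bulky chlorosilane; the secondary hydroxyl next to the ester is slower.

Step 4
Reactants: 4 methyl (2S)-3-[(tert-butyldimethylsilyl)oxy]-2-hydroxypropanoate
Product: 5 methyl (2S)-3-[(tert-butyldimethylsilyl)oxy]-2-[(trifluoromethanesulfonyl)oxy]propanoate
Conditions: Tf2O, 2,6-lutidine, CH2Cl2, −78 °C
Reagents that add atoms: trifluoromethanesulfonic anhydride, O=S(=O)(OS(=O)(=O)C(F)(F)F)C(F)(F)F
Why: O-sulfonylation with a hindered pyridine base leaves the C–O bond intact, so the (S) configuration is kept; the triflate should be used at once.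

Step 5
Reactants: 5 methyl (2S)-3-[(tert-butyldimethylsilyl)oxy]-2-[(trifluoromethanesulfonyl)oxy]propanoate; 6 5-bromosalicylaldehyde
Product: 7 methyl (2R)-2-(4-bromo-2-formylphenoxy)-3-[(tert-butyldimethylsilyl)oxy]propanoate
Conditions: K2CO3, MeCN, 0 °C → rt
Reagents that add atoms: none
Why: SN2 displacement of an α-triflyloxy ester by a phenoxide (Williamson type) inverts the carbon and sets (R)-C8; the weakly basic salicylaldehyde phenoxide should limit elimination and enolisation, and the oxygen used is the one para to bromine.

Step 6
Reactants: 7 methyl (2R)-2-(4-bromo-2-formylphenoxy)-3-[(tert-butyldimethylsilyl)oxy]propanoate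
Product: 8 methyl (2R)-2-[4-bromo-2-(formyloxy)phenoxy]-3-[(tert-butyldimethylsilyl)oxy]propanoate
Conditions: mCPBA, CH2Cl2, 0 °C → rt
Reagents that add atoms: 3-chloroperbenzoic acid, O=C(OO)c1cccc(Cl)c1
Why: Baeyer–Villiger (Dakin-type) oxidation of an ortho-alkoxybenzaldehyde; the aryl group migrates in the Criegee adduct, turning the formyl group into the ring B oxygen meta to bromine.

Step 7
Reactants: 8 methyl (2R)-2-[4-bromo-2-(formyloxy)phenoxy]-3-[(tert-butyldimethylsilyl)oxy]propanoate
Product: 9 (2R)-2-(4-bromo-2-hydroxyphenoxy)-3-[(tert-butyldimethylsilyl)oxy]-N-methoxy-N-methylpropanamide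
Conditions: MeNHOMe·HCl, iPrMgCl, THF, −20 → 0 °C; aq NH4Cl
Reagents that add atoms: N,O-dimethylhydroxylamine hydrochloride, CNOC.Cl
Why: Weinreb amide formation from the methyl ester with the chloromagnesium amide; the same reagent cleaves the aryl formate, and any benzodioxinone lactone formed from the freed phenoxide is opened to the same amide.

Step 8
Reactants: 9 (2R)-2-(4-bromo-2-hydroxyphenoxy)-3-[(tert-butyldimethylsilyl)oxy]-N-methoxy-N-methylpropanamide
Product: 10 (2R)-2-{4-bromo-2-[(tert-butyldimethylsilyl)oxy]phenoxy}-3-[(tert-butyldimethylsilyl)oxy]-N-methoxy-N-methylpropanamide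
Conditions: TBSCl, imidazole, DMF, rt
Reagents that add atoms: tert-butyldimethylsilyl chloride, CC(C)(C)[Si](C)(C)Cl
Why: Phenol silylation; it keeps the ring B phenol from quenching the Grignard reagent and from forming a cyclic hemiketal with the coming ketone, and it is removed later together with the other silyl groups.

Step 9
Reactants: 11 4-bromo-2,6-dimethoxyphenol
Product: 12 (4-bromo-2,6-dimethoxyphenoxy)(tert-butyl)dimethylsilane
Conditions: TBSCl, imidazole, DMAP (cat.), DMF, 40 °C
Reagents that add atoms: tert-butyldimethylsilyl chloride, CC(C)(C)[Si](C)(C)Cl
Why: Silylation of the hindered ring A phenol so that the aryl bromide can be converted to a Grignard reagent.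

Step 10
Reactants: 12 (4-bromo-2,6-dimethoxyphenoxy)(tert-butyl)dimethylsilane; 10 (2R)-2-{4-bromo-2-[(tert-butyldimethylsilyl)oxy]phenoxy}-3-[(tert-butyldimethylsilyl)oxy]-N-methoxy-N-methylpropanamide
Product: 14 (2R)-2-{4-bromo-2-[(tert-butyldimethylsilyl)oxy]phenoxy}-3-[(tert-butyldimethylsilyl)oxy]-1-{4-[(tert-butyldimethylsilyl)oxy]-3,5-dimethoxyphenyl}propan-1-one, via arylmagnesium bromide 13 (not isolated)
Conditions: 12, Mg, THF, 50 °C (decant from excess Mg); then 10, THF, −20 → 0 °C; cold aq NH4Cl
Reagents that add atoms: none
Why: Grignard formation by magnesium insertion followed by Weinreb ketone synthesis; the chelated tetrahedral adduct prevents over-addition and keeps C8 non-enolisable until the cold quench, and the ring B bromide does not exchange with an arylmagnesium halide at this temperature.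

Step 11
Reactants: 14 the aryl ketone of step 10
Product: 15 (2R)-2-{4-bromo-2-[(tert-butyldimethylsilyl)oxy]phenoxy}-3-[(tert-butyldimethylsilyl)oxy]-1-{4-[(tert-butyldimethylsilyl)oxy]-3,5-dimethoxyphenyl}propan-1-ol (both C1 epimers, C1 being C7)
Conditions: NaBH4, CeCl3·7H2O, MeOH–THF, −40 °C
Reagents that add atoms: none
Why: Luche-type borohydride reduction of the aryl ketone; the cerium salt and low temperature should suppress enolisation at C8, and the C7 epimer mixture is acceptable because both epimers converge in step 13.

Step 12
Reactants: 15 the tris-silyl carbinol of step 11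
Product: 16 (2R)-2-(4-bromo-2-hydroxyphenoxy)-1-(4-hydroxy-3,5-dimethoxyphenyl)propane-1,3-diol (both C1 epimers)
Conditions: Bu4NF, AcOH, THF, 0 °C → rt
Reagents that add atoms: none
Why: Fluoride cleavage of the two aryl silyl ethers and the primary alkyl silyl ether in one operation; acetic acid buffers the phenoxides so that no base-mediated chemistry starts at C7.

Step 13
Reactants: 16 (2R)-2-(4-bromo-2-hydroxyphenoxy)-1-(4-hydroxy-3,5-dimethoxyphenyl)propane-1,3-diol (both C1 epimers)
Product: 18 trans bromobenzodioxane [(2R,3R)-6-bromo-3-(4-hydroxy-3,5-dimethoxyphenyl)-2,3-dihydro-1,4-benzodioxin-2-yl]methanol, via para-quinone methide 17 (not isolated)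
Conditions: Amberlyst 15 (polystyrene sulfonic acid resin, H+ form), MeCN–toluene, 50 °C, high dilution
Reagents that add atoms: none
Why: The sulfonic acid protonates the C7 hydroxyl of either epimer of 16 and water leaves with the push of the para-hydroxyl of ring A, giving quinone methide 17 or its O-protonated form; this is the known behaviour of 4-hydroxybenzyl alcohols, and the closest known reaction type is the acid-mediated cyclisation of 8-O-4' neolignan diols to 2-aryl-1,4-benzodioxanes. The free ring B phenol then adds to the exocyclic methide carbon C7 in an intramolecular oxa-conjugate (1,6-) addition, a 6-exo-trig closure that forms the O–C7 bond and the 1,4-dioxane ring while ring A rearomatises. Regiochemistry is not at issue, because the oxygen para to bromine is already bonded to C8 and only the oxygen meta to bromine is free. The only new stereocentre is C7 and it is controlled by C8: the C7–O bond of the product can re-ionise through 17 under the same conditions, so the closure is reversible and should settle on the trans isomer, with ring A and the hydroxymethyl group both pseudo-equatorial on the half-chair dioxane, which is (7R,8R) from (8R). No bond to C8 is broken (its descriptor in 17 reads S only because the substituent priorities change), so the enantiomeric purity set in step 5 should be carried through provided 17 is trapped faster than it tautomerises to the C7–C8 enol ether; the six-membered intramolecular trap and the absence of base favour this. The C9 hydroxyl does not compete, since its attack would give an oxetane, and capture of 17 by another molecule is reversible and is disfavoured by dilution. The two methoxy groups flanking the ring A phenol make the ionisation easy enough for a mild heterogeneous acid at moderate temperature, so the step can be run on the unprotected tetraol.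

Step 14
Reactants: 19 3,5-dihydroxybenzaldehyde
Product: 20 5-ethenylbenzene-1,3-diol (3,5-dihydroxystyrene)
Conditions: Ph3PCH3Br, KOtBu (excess), THF, 0 °C → rt
Reagents that add atoms: methyltriphenylphosphonium bromide, C[P+](c1ccccc1)(c1ccccc1)c1ccccc1.[Br-]
Why: Wittig methylenation with excess ylide to cover the two phenols; the meta phenoxides are not conjugated with the formyl group and leave it reactive, and the styrene is taken on without storage.

Step 15
Reactants: 20 5-ethenylbenzene-1,3-diol
Product: 21 5-ethenyl-1,3-phenylene diacetate (3,5-diacetoxystyrene)
Conditions: Ac2O, Et3N, DMAP (cat.), CH2Cl2, 0 °C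
Reagents that add atoms: acetic anhydride, CC(=O)OC(C)=O
Why: Acetylation of both phenols gives a styrene that resists polymerisation and oxidation under the coupling conditions.

Step 16
Reactants: 18 trans bromobenzodioxane; 21 3,5-diacetoxystyrene
Product: 22 5-[(E)-2-[(2R,3R)-3-(4-hydroxy-3,5-dimethoxyphenyl)-2-(hydroxymethyl)-2,3-dihydro-1,4-benzodioxin-6-yl]ethenyl]-1,3-phenylene diacetate
Conditions: Pd(OAc)2 (cat.), P(o-tol)3, Et3N, DMF, 100 °C, degassed
Reagents that add atoms: none
Why: Mizoroki–Heck reaction: oxidative addition of the aryl bromide to zerovalent palladium, syn insertion at the unsubstituted styrene terminus and syn β-hydride elimination should give the E stilbene. Any acetyl transfer onto the free hydroxyls of 18 is of no consequence because step 17 removes all acetates.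

Step 17
Reactants: 22 the stilbene diacetate of step 16
Product: 23 5-[(E)-2-[(2R,3R)-3-(4-hydroxy-3,5-dimethoxyphenyl)-2-(hydroxymethyl)-2,3-dihydro-1,4-benzodioxin-6-yl]ethenyl]benzene-1,3-diol
Conditions: K2CO3 (cat.), MeOH, 0 °C → rt, degassed; AcOH quench
Reagents that add atoms: none
Why: Zemplén-type transesterification of aryl acetates; cold, short, oxygen-free treatment should spare the stilbene and the C7–O bond, and any reversible opening at C7 would reclose to the same trans isomer.

## Compound list

1 | L-serine | N[C@@H](CO)C(=O)O | starting material
2 | (S)-glyceric acid | O[C@@H](CO)C(=O)O | intermediate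
3 | methyl (2S)-2,3-dihydroxypropanoate | COC(=O)[C@@H](O)CO | intermediate
4 | methyl (2S)-3-[(tert-butyldimethylsilyl)oxy]-2-hydroxypropanoate | COC(=O)[C@@H](O)CO[Si](C)(C)C(C)(C)C | intermediate
5 | methyl (2S)-3-[(tert-butyldimethylsilyl)oxy]-2-[(trifluoromethanesulfonyl)oxy]propanoate | COC(=O)[C@@H](OS(=O)(=O)C(F)(F)F)CO[Si](C)(C)C(C)(C)C | intermediate
6 | 5-bromosalicylaldehyde (5-bromo-2-hydroxybenzaldehyde) | O=Cc1cc(Br)ccc1O | starting material
7 | methyl (2R)-2-(4-bromo-2-formylphenoxy)-3-[(tert-butyldimethylsilyl)oxy]propanoate | COC(=O)[C@H](Oc1ccc(Br)cc1C=O)CO[Si](C)(C)C(C)(C)C | intermediate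
8 | methyl (2R)-2-[4-bromo-2-(formyloxy)phenoxy]-3-[(tert-butyldimethylsilyl)oxy]propanoate | COC(=O)[C@H](Oc1ccc(Br)cc1OC=O)CO[Si](C)(C)C(C)(C)C | intermediate
9 | (2R)-2-(4-bromo-2-hydroxyphenoxy)-3-[(tert-butyldimethylsilyl)oxy]-N-methoxy-N-methylpropanamide | CON(C)C(=O)[C@H](Oc1ccc(Br)cc1O)CO[Si](C)(C)C(C)(C)C | intermediate
10 | (2R)-2-{4-bromo-2-[(tert-butyldimethylsilyl)oxy]phenoxy}-3-[(tert-butyldimethylsilyl)oxy]-N-methoxy-N-methylpropanamide | CON(C)C(=O)[C@H](Oc1ccc(Br)cc1O[Si](C)(C)C(C)(C)C)CO[Si](C)(C)C(C)(C)C | intermediate
11 | 4-bromo-2,6-dimethoxyphenol | COc1cc(Br)cc(OC)c1O | starting material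
12 | (4-bromo-2,6-dimethoxyphenoxy)(tert-butyl)dimethylsilane | COc1cc(Br)cc(OC)c1O[Si](C)(C)C(C)(C)C | intermediate
13 | {4-[(tert-butyldimethylsilyl)oxy]-3,5-dimethoxyphenyl}magnesium bromide (not isolated) | COc1cc([Mg]Br)cc(OC)c1O[Si](C)(C)C(C)(C)C | intermediate
14 | (2R)-2-{4-bromo-2-[(tert-butyldimethylsilyl)oxy]phenoxy}-3-[(tert-butyldimethylsilyl)oxy]-1-{4-[(tert-butyldimethylsilyl)oxy]-3,5-dimethoxyphenyl}propan-1-one | COc1cc(C(=O)[C@H](Oc2ccc(Br)cc2O[Si](C)(C)C(C)(C)C)CO[Si](C)(C)C(C)(C)C)cc(OC)c1O[Si](C)(C)C(C)(C)C | intermediate
15 | (2R)-2-{4-bromo-2-[(tert-butyldimethylsilyl)oxy]phenoxy}-3-[(tert-butyldimethylsilyl)oxy]-1-{4-[(tert-butyldimethylsilyl)oxy]-3,5-dimethoxyphenyl}propan-1-ol, both C1 epimers | COc1cc(C(O)[C@H](Oc2ccc(Br)cc2O[Si](C)(C)C(C)(C)C)CO[Si](C)(C)C(C)(C)C)cc(OC)c1O[Si](C)(C)C(C)(C)C | intermediate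
16 | (2R)-2-(4-bromo-2-hydroxyphenoxy)-1-(4-hydroxy-3,5-dimethoxyphenyl)propane-1,3-diol, both C1 epimers | COc1cc(C(O)[C@H](Oc2ccc(Br)cc2O)CO)cc(OC)c1O | intermediate
17 | 4-[(2S)-2-(4-bromo-2-hydroxyphenoxy)-3-hydroxypropylidene]-2,6-dimethoxycyclohexa-2,5-dien-1-one (para-quinone methide, not isolated; same spatial arrangement at C8 as in 16) | COC1=CC(=C[C@H](Oc2ccc(Br)cc2O)CO)C=C(OC)C1=O | intermediate
18 | [(2R,3R)-6-bromo-3-(4-hydroxy-3,5-dimethoxyphenyl)-2,3-dihydro-1,4-benzodioxin-2-yl]methanol (trans) | COc1cc([C@H]2Oc3cc(Br)ccc3O[C@@H]2CO)cc(OC)c1O | intermediate
19 | 3,5-dihydroxybenzaldehyde | O=Cc1cc(O)cc(O)c1 | starting material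
20 | 5-ethenylbenzene-1,3-diol | C=Cc1cc(O)cc(O)c1 | intermediate
21 | 5-ethenyl-1,3-phenylene diacetate | C=Cc1cc(OC(C)=O)cc(OC(C)=O)c1 | intermediate
22 | 5-[(E)-2-[(2R,3R)-3-(4-hydroxy-3,5-dimethoxyphenyl)-2-(hydroxymethyl)-2,3-dihydro-1,4-benzodioxin-6-yl]ethenyl]-1,3-phenylene diacetate | COc1cc([C@H]2Oc3cc(/C=C/c4cc(OC(C)=O)cc(OC(C)=O)c4)ccc3O[C@@H]2CO)cc(OC)c1O | intermediate
23 | 5-[(E)-2-[(2R,3R)-3-(4-hydroxy-3,5-dimethoxyphenyl)-2-(hydroxymethyl)-2,3-dihydro-1,4-benzodioxin-6-yl]ethenyl]benzene-1,3-diol | COc1cc([C@H]2Oc3cc(/C=C/c4cc(O)cc(O)c4)ccc3O[C@@H]2CO)cc(OC)c1O | target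

## Step count and risks

Total step count: 17. Longest linear sequence: 14 steps from L-serine (steps 1–8, 10–13, 16, 17). Step 9 prepares the ring A fragment and steps 14–15 the styrene.

**Step 13 (key step).**
- *What may go wrong:* erosion of the C8 configuration if 17 or its cation tautomerises to the C7–C8 enol ether before it is trapped; intermolecular capture of 17 leading to oligomers; incomplete cis-to-trans equilibration; fragmentation of the benzylic cation with loss of C9 as formaldehyde.
- *Fallback:* generate the same quinone methide without acid. Setting out from 15, the C7 hydroxyl is acetylated (Ac2O, DMAP, pyridine) to (2R)-2-{4-bromo-2-[(tert-butyldimethylsilyl)oxy]phenoxy}-3-[(tert-butyldimethylsilyl)oxy]-1-{4-[(tert-butyldimethylsilyl)oxy]-3,5-dimethoxyphenyl}propyl acetate F1. Bu4NF in THF then removes the silyl groups. The ring A phenoxide expels acetate by 1,6-elimination, a known way to para-quinone methides from 4-silyloxybenzyl acetates, and the ring B phenoxide closes the ring. Any cis isomer is equilibrated with K2CO3 in DMF through the retro-oxa-Michael and oxa-Michael pair. The sequence comes back to the route at 18.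

**Step 5.**
- *What may go wrong:* partial loss of enantiopurity through enolisation of the α-triflyloxy ester or of the product; elimination; decomposition of the triflate on handling.
- *Fallback:* couple alcohol 4 directly with 6 by a Mitsunobu reaction (PPh3, DIAD, toluene, 0 °C → rt). This also inverts the carbinol carbon and gives 7 without the triflate. It sets out from 4, returns at 7, makes no new compound and is entered as F0.

**Step 10 (together with step 11).**
- *What may go wrong:* enolisation of the α-aryloxy ketone 14 during quench, purification or reduction, eroding C8; β-elimination of the silyloxy group.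
- *Fallback:* avoid the ketone. Setting out from 8, NaHCO3 in MeOH removes the formate to give methyl (2R)-2-(4-bromo-2-hydroxyphenoxy)-3-[(tert-butyldimethylsilyl)oxy]propanoate F2. TBSCl and imidazole give methyl (2R)-2-{4-bromo-2-[(tert-butyldimethylsilyl)oxy]phenoxy}-3-[(tert-butyldimethylsilyl)oxy]propanoate F3. iBu2AlH at −78 °C converts F3 to the diisobutylaluminium hemiacetal F4, which is not isolated and is treated in the same flask with 13. The aldehyde is released only in the presence of the Grignard reagent and is captured as carbinol 15, where the route is rejoined.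

**Step 16.**
- *What may go wrong:* slow oxidative addition into an electron-rich aryl bromide that also carries a free phenol; arylation at the internal styrene carbon giving the 1,1-diarylethene; catalyst decomposition before conversion is complete.
- *Fallback:* form the alkene by metathesis. Setting out from 18, Suzuki–Miyaura vinylation with potassium vinyltrifluoroborate (PdCl2(dppf), Et3N, n-PrOH, 80 °C) gives [(2R,3R)-6-ethenyl-3-(4-hydroxy-3,5-dimethoxyphenyl)-2,3-dihydro-1,4-benzodioxin-2-yl]methanol F5. Cross-metathesis of F5 with an excess of 21 using the second-generation Grubbs catalyst (H2IMes)(PCy3)Cl2Ru=CHPh in CH2Cl2 at 40 °C should give the E stilbene 22, where the route is rejoined.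

## Further compounds

F0 | step 5 | none | none
F1 | step 13 | (2R)-2-{4-bromo-2-[(tert-butyldimethylsilyl)oxy]phenoxy}-3-[(tert-butyldimethylsilyl)oxy]-1-{4-[(tert-butyldimethylsilyl)oxy]-3,5-dimethoxyphenyl}propyl acetate, both C1 epimers | COc1cc(C(OC(C)=O)[C@H](Oc2ccc(Br)cc2O[Si](C)(C)C(C)(C)C)CO[Si](C)(C)C(C)(C)C)cc(OC)c1O[Si](C)(C)C(C)(C)C
F2 | step 10 | methyl (2R)-2-(4-bromo-2-hydroxyphenoxy)-3-[(tert-butyldimethylsilyl)oxy]propanoate | COC(=O)[C@H](Oc1ccc(Br)cc1O)CO[Si](C)(C)C(C)(C)C
F3 | step 10 | methyl (2R)-2-{4-bromo-2-[(tert-butyldimethylsilyl)oxy]phenoxy}-3-[(tert-butyldimethylsilyl)oxy]propanoate | COC(=O)[C@H](Oc1ccc(Br)cc1O[Si](C)(C)C(C)(C)C)CO[Si](C)(C)C(C)(C)C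
F4 | step 10 | diisobutylaluminium hemiacetal of F3 (not isolated, hemiacetal carbon unassigned) | COC(O[Al](CC(C)C)CC(C)C)[C@H](Oc1ccc(Br)cc1O[Si](C)(C)C(C)(C)C)CO[Si](C)(C)C(C)(C)C
F5 | step 16 | [(2R,3R)-6-ethenyl-3-(4-hydroxy-3,5-dimethoxyphenyl)-2,3-dihydro-1,4-benzodioxin-2-yl]methanol | COc1cc([C@H]2Oc3cc(C=C)ccc3O[C@@H]2CO)cc(OC)c1O
A1 | alternative 1 | isopropylidene-protected resorcylate stilbene with ring A MOM ether and C9 silyl ether | COc1cc([C@H]2Oc3cc(/C=C/c4cc(O)cc5OC(C)(C)OC(=O)c45)ccc3O[C@@H]2CO[Si](C)(C)C(C)(C)C)cc(OC)c1OCOC
A2 | alternative 1 | diketo-dioxinone attached to the benzodioxane cinnamoyl unit | COc1cc([C@H]2Oc3cc(/C=C/C(=O)CC(=O)CC4=CC(=O)OC(C)(C)O4)ccc3O[C@@H]2CO[Si](C)(C)C(C)(C)C)cc(OC)c1OCOC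
A3 | alternative 2 | trans 2-aryl-3-vinyl-1,4-benzodioxane methyl ester with ring A benzyl ether | COc1cc([C@H]2Oc3cc(C(=O)OC)ccc3O[C@@H]2C=C)cc(OC)c1OCc1ccccc1
A4 | alternative 2 | 4-benzyloxy-3,5-dimethoxybenzaldehyde dimethyl acetal | COc1cc(C(OC)OC)cc(OC)c1OCc1ccccc1
A5 | alternative 2 | methyl 3-hydroxy-4-{[(1Z)-3-(trimethylsilyl)prop-1-en-1-yl]oxy}benzoate (drawn as the Z enol ether) | COC(=O)c1ccc(O/C=C\C[Si](C)(C)C)c(O)c1
A6 | alternative 3 | trans benzodioxane aldehyde with free C9 hydroxyl and ring A MOM ether | COc1cc([C@H]2Oc3cc(C=O)ccc3O[C@@H]2CO)cc(OC)c1OCOC
A7 | alternative 3 | 4-hydroxy-3-{(R)-[3,5-dimethoxy-4-(methoxymethoxy)phenyl][(2S)-oxiran-2-yl]methoxy}benzaldehyde | COc1cc([C@@H](Oc2cc(C=O)ccc2O)[C@@H]2CO2)cc(OC)c1OCOC
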